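Slowness is what separates these flasks: Sunday's cold flask took 2.50 h to show 11.8% of intermediate A, and Tuesday's warmer one showed 12.7% after 5.00 min. Scaling those times to equal amounts gives the clock ratio, how many times as long Sunday's flask needed as Tuesday's to reach the same amount of intermediate A: 32.3. It is a reading with scatter in it, and the charges differed too, 0.10 M against 0.40 M, so it holds for these flasks only if the charge leaves the path of intermediate A alone.

| setting | Sunday's | Tuesday's | delta | theta | epsilon | eta |
|---|---|---|---|---|---|---|
| substrate | 0.10 M | 0.40 M | 0.20 M | 0.20 M | 0.20 M | 0.20 M |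
| temperature | −12 °C | 15 °C | 0 °C | 25 °C | −25 °C |  |
| remark | run made earlier | run made earlier |  |  |  | at −25 °C until 80 min, from then on at 25 °C |
| time |  |  | 2.5 h | 2.5 h | 2.5 h | 2.5 h |

Sunday's run (percent of the substrate charged)

| time / h | intermediate A / % | target / % |
|---|---|---|
| 0.417 | 2.6 | 0.5 |
| 0.667 | 3.9 | 0.8 |
| 0.833 | 4.4 | 0.2 |
| 1.50 | 7.3 | 0.2 |
| 2.50 | 11.8 | 1.4 |
| 4.00 | 14.6 | 0.7 |
| 5.00 | 16.9 | 2.5 |

Tuesday's run (percent of the substrate charged)

| time / min | intermediate A / % | target / % |
|---|---|---|
| 5.00 | 12.7 | 0.3 |
| 15.0 | 19.2 | 4.6 |
| 25.0 | 17.0 | 13.6 |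
| 40.0 | 10.4 | 29.5 |
| 60.0 | 5.7 | 46.2 |
| 80.0 | 1.9 | 54.5 |

(each reading ± 0.5 percentage points)

- the analysis behind the earlier runs scatters by 0.5 percentage points, standard deviation

- which flask leads in amount of intermediate A, in percent of the substrate charged ("all alike" within 1.5 percentage points) (delta / theta / epsilon / eta / all alike)
- how much intermediate A is there at the end, in percent of the substrate charged: delta
- how much intermediate A is there at the end, in percent of the substrate charged: theta
- how much intermediate A is there at the end, in percent of the substrate charged: epsilon
- how much intermediate A is there at the end, in percent of the substrate charged: eta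

Two chemists argue over this. The first holds to straight lines: intermediate A piles up at its opening rate. With the clock ratio spread evenly over the degrees, Tuesday's opening rate carried to theta reaches the whole charge in 10.9 min, so he bets on theta.

The second holds that temperature changes the pace and not the path, so each flask's hours can be told as Tuesday's minutes, which others call a master curve. Tuesday's intermediate A peaked at 19.2% after 15.0 min, the highest reading, and fell to 1.9% by 80.0 min.

I side with her. Delta's 2.5 h count as 21.8 min, between Tuesday's readings at 15.0 min and 25.0 min, which gives 17.7%. Theta's count as 543 min, and the warm part of eta as 254 min. Both lie far beyond Tuesday's last reading, so I expect next to no intermediate A in either. Epsilon's hours count as 0.469 h on Sunday's clock, which gives 2.87%.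

The forecast, which treats the flask as “consecutive first-order steps”, names delta as leader with 18.5% for delta, 0% for theta, 2% for epsilon and 0.02% for eta, so it stands below my figure for epsilon.

The flasks give 17.1% in delta, which leads, with 1.98% in epsilon, 0.0273% in eta and 0% in theta. My reckoning stood 0.60 percentage points high on delta and 0.89 points high on epsilon.

    2 substrate → self-condensation product (k = 0.510 M⁻¹ h⁻¹, Ea = 59.0 kJ mol⁻¹)
    target → over-reaction product (k = 3.20 × 10⁻⁴ h⁻¹, Ea = 110 kJ mol⁻¹)
    intermediate A → intermediate B (k = 0.780 h⁻¹, Ea = 78.0 kJ mol⁻¹)
    substrate + intermediate B → side product (k = 1.40 M⁻¹ h⁻¹, Ea = 59.0 kJ mol⁻¹)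
    substrate → intermediate A (k = 0.320 h⁻¹, Ea = 82.0 kJ mol⁻¹)
    intermediate B → target (k = 0.720 h⁻¹, Ea = 80.0 kJ mol⁻¹)
    (constants at 0 °C)

The straight line keeps its ground at short clock times: in epsilon, intermediate A went from 1.02% after 1.25 h to 1.98% after 2.50 h, twice the amount, with 94.4% of the substrate still there. Theta repeated at 0 °C drops from 543 min to 21.8 min on Tuesday's clock, which again gives 17.7%; that flask holds 17.1% of intermediate A, with 31.7% of the substrate left.

The readings are simulated for an exercise; the scatter is artificial.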